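**Retrosynthetic overview**
1. Target ⇒ global O-debenzylation and C3–O acylation: pentabenzyl (–)-epigallocatechin 17 + 4-(benzyloxy)benzoyl chloride 21.
2. 17 ⇒ flavan-3-one 16 (2,3-cis set by L-Selectride) ⇒ Curtius degradation of chromene acid 12 ⇒ chromene aldehyde 11.
3. 11 ⇒ salicylaldehyde 4 + cinnamaldehyde 8: a catalyst-controlled oxa-Michael addition makes O1–C2 (sets 2R), then an intramolecular aldol condensation makes C3–C4 and closes the pyran ring.
4. 4 ⇐ phloroglucinol; 8 ⇐ 3,4,5-trihydroxybenzaldehyde + formyl ylide; 21 ⇐ methyl 4-hydroxybenzoate.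
5. Ring order: rings A and B and the benzoate ring are bought as arenes; the pyran C ring is the only ring formed (step 5).

Assumption: the (S)-diarylprolinol silyl ether is assigned to the (2R)-chromene by the usual shielding model (attack anti to the CPh2OSi group), to be confirmed at 17 by optical rotation and chiral HPLC; the non-isolated species 9 and 10 are written catalyst-free although in the flask they are bound to the catalyst as enamine/iminium.

**Route**

Step 1
Reactants: 1 phloroglucinol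
Product: 3 2,4,6-trihydroxybenzaldehyde, via aryl iminium salt 2 (not isolated)
Conditions: POCl3 (1.1 equiv), DMF, EtOAc, 0 °C → rt; then H2O, rt
Reagents that add atoms: N,N-dimethylformamide CN(C)C=O (formyl carbon); water O (aldehyde oxygen); phosphoryl chloride O=P(Cl)(Cl)Cl (only the chloride counter-ion of 2)
Why: Vilsmeier–Haack formylation of the very electron-rich triol stops at mono-formylation with one equivalent of reagent, and water hydrolyses the iminium salt to the aldehyde.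

Step 2
Reactants: 3 2,4,6-trihydroxybenzaldehyde
Product: 4 2,4-bis(benzyloxy)-6-hydroxybenzaldehyde
Conditions: BnBr (2.05 equiv), K2CO3 (2.1 equiv), DMF, 0 °C → rt
Reagents that add atoms: benzyl bromide BrCc1ccccc1
Why: Williamson etherification takes the para-OH and one ortho-OH, while the remaining ortho-OH is hydrogen-bonded to the aldehyde and is the least reactive.

Step 3
Reactants: 5 3,4,5-trihydroxybenzaldehyde
Product: 6 3,4,5-tris(benzyloxy)benzaldehyde
Conditions: BnBr (3.5 equiv), K2CO3, cat. KI, DMF, 60 °C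
Reagents that add atoms: benzyl bromide BrCc1ccccc1
Why: Exhaustive Williamson etherification of three unhindered phenols.

Step 4
Reactants: 6 3,4,5-tris(benzyloxy)benzaldehyde; 7 (triphenylphosphoranylidene)acetaldehyde
Product: 8 (E)-3-[3,4,5-tris(benzyloxy)phenyl]prop-2-enal
Conditions: 7 (1.1 equiv), toluene, 80 °C
Reagents that add atoms: none
Why: Wittig olefination with a stabilised ylide gives the (E)-enal.

Step 5
Reactants: 4 2,4-bis(benzyloxy)-6-hydroxybenzaldehyde; 8 (E)-3-[3,4,5-tris(benzyloxy)phenyl]prop-2-enal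
Product: 11 (2R)-5,7-bis(benzyloxy)-2-[3,4,5-tris(benzyloxy)phenyl]-2H-chromene-3-carbaldehyde, via oxa-Michael adduct 9 (not isolated), via aldol adduct 10 (not isolated)
Conditions: (S)-α,α-diphenylprolinol triethylsilyl ether (20 mol %), 2-nitrobenzoic acid (20 mol %), 4 Å MS, toluene, rt
Reagents that add atoms: none
Why: Iminium activation of 8 lets the phenol of 4 add to the β-carbon on the face away from the CPh2OSiEt3 group (oxa-Michael, sets C2 as R), and the resulting enamine closes the pyran ring onto the aryl aldehyde by an intramolecular aldol condensation.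

Step 6
Reactants: 11 (2R)-chromene-3-carbaldehyde
Product: 12 (2R)-5,7-bis(benzyloxy)-2-[3,4,5-tris(benzyloxy)phenyl]-2H-chromene-3-carboxylic acid
Conditions: NaClO2, NaH2PO4, 2-methyl-2-butene (excess), t-BuOH/THF/H2O, 0 °C → rt
Reagents that add atoms: sodium chlorite [Na+].[O-]Cl=O
Why: Pinnick oxidation converts the enal to the acid without touching the alkene, the benzyl ethers or C2; the scavenger protects the electron-rich rings from HOCl.

Step 7
Reactants: 12 (2R)-chromene-3-carboxylic acid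
Product: 16 (2R)-5,7-bis(benzyloxy)-2-[3,4,5-tris(benzyloxy)phenyl]chroman-3-one, via acyl azide 13 (not isolated), via vinyl isocyanate 14 (not isolated), via enamine 15 (not isolated)
Conditions: DPPA, Et3N, toluene, 0 °C → rt, then 85 °C; then 2 M aq. HCl/THF, 45 °C; crude ketone used at once
Reagents that add atoms: water O (ketone oxygen); diphenylphosphoryl azide O=P(N=[N+]=[N-])(Oc1ccccc1)Oc1ccccc1 (nitrogen of 13–15 only)
Why: Curtius rearrangement (DPPA) replaces the C3 carboxyl by nitrogen without touching C2, and hydrolysis of the vinyl isocyanate through the enamine gives the C3 ketone, the established way from 2H-chromene-3-carboxylic acids to chroman-3-ones.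

Step 8
Reactants: 16 (2R)-chroman-3-one
Product: 17 (2R,3R)-5,7-bis(benzyloxy)-2-[3,4,5-tris(benzyloxy)phenyl]chroman-3-ol
Conditions: L-Selectride, THF, –78 °C; then AcOH
Reagents that add atoms: none
Why: The bulky hydride attacks the C3 carbonyl from the face opposite the C2 aryl group, so the new hydroxyl ends cis to the aryl (3R), the known outcome for benzylated flavan-3-ones.

Step 9
Reactants: 18 methyl 4-hydroxybenzoate
Product: 19 methyl 4-(benzyloxy)benzoate
Conditions: BnBr, K2CO3, acetone, reflux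
Reagents that add atoms: benzyl bromide BrCc1ccccc1
Why: Williamson etherification of an acidic phenol.

Step 10
Reactants: 19 methyl 4-(benzyloxy)benzoate
Product: 20 4-(benzyloxy)benzoic acid
Conditions: NaOH, MeOH/THF/H2O, 60 °C; then aq. HCl
Reagents that add atoms: sodium hydroxide [Na+].[OH-]
Why: Saponification of the methyl ester; the benzyl ether is stable to base.

Step 11
Reactants: 20 4-(benzyloxy)benzoic acid
Product: 21 4-(benzyloxy)benzoyl chloride
Conditions: (COCl)2, cat. DMF, CH2Cl2, 0 °C → rt; evaporate, use crude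
Reagents that add atoms: oxalyl chloride O=C(Cl)C(Cl)=O
Why: DMF-catalysed acid chloride formation gives the reactive acyl donor needed for the hindered axial 3-OH.

Step 12
Reactants: 17 (2R,3R)-chroman-3-ol; 21 4-(benzyloxy)benzoyl chloride
Product: 22 (2R,3R)-5,7-bis(benzyloxy)-2-[3,4,5-tris(benzyloxy)phenyl]chroman-3-yl 4-(benzyloxy)benzoate
Conditions: Et3N, DMAP (0.2 equiv), CH2Cl2, 0 °C → rt
Reagents that add atoms: none
Why: DMAP-catalysed O-acylation takes place at oxygen, so C3 keeps its configuration and C2 is not epimerised.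

Step 13
Reactants: 22 hexabenzyl ester
Product: 23 epigallocatechin 3-O-(4-hydroxybenzoate)
Conditions: H2 (1 atm), 20% Pd(OH)2/C, THF/MeOH, rt; filter under N2, purify on Sephadex LH-20
Reagents that add atoms: none
Why: Hydrogenolysis over Pearlman's catalyst removes all six benzyl ethers and leaves the ester and the C2–O1 bond intact, as in known gallate-ester catechin syntheses.

**Compound list**
1 | phloroglucinol (benzene-1,3,5-triol) | Oc1cc(O)cc(O)c1 | starting material
2 | dimethyl(2,4,6-trihydroxybenzylidene)iminium chloride | C[N+](C)=Cc1c(O)cc(O)cc1O.[Cl-] | intermediate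
3 | 2,4,6-trihydroxybenzaldehyde | O=Cc1c(O)cc(O)cc1O | intermediate
4 | 2,4-bis(benzyloxy)-6-hydroxybenzaldehyde | O=Cc1c(O)cc(OCc2ccccc2)cc1OCc1ccccc1 | intermediate
5 | 3,4,5-trihydroxybenzaldehyde | O=Cc1cc(O)c(O)c(O)c1 | starting material
6 | 3,4,5-tris(benzyloxy)benzaldehyde | O=Cc1cc(OCc2ccccc2)c(OCc2ccccc2)c(OCc2ccccc2)c1 | intermediate
7 | (triphenylphosphoranylidene)acetaldehyde | O=CC=P(c1ccccc1)(c1ccccc1)c1ccccc1 | starting material
8 | (E)-3-[3,4,5-tris(benzyloxy)phenyl]prop-2-enal | O=C/C=C/c1cc(OCc2ccccc2)c(OCc2ccccc2)c(OCc2ccccc2)c1 | intermediate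
9 | (3S)-3-[3,5-bis(benzyloxy)-2-formylphenoxy]-3-[3,4,5-tris(benzyloxy)phenyl]propanal (oxa-Michael adduct; same spatial arrangement as C2 of 11) | O=CC[C@H](Oc1cc(OCc2ccccc2)cc(OCc2ccccc2)c1C=O)c1cc(OCc2ccccc2)c(OCc2ccccc2)c(OCc2ccccc2)c1 | intermediate
10 | 5,7-bis(benzyloxy)-4-hydroxy-2-[3,4,5-tris(benzyloxy)phenyl]chromane-3-carbaldehyde (aldol adduct; C2 as in 11, CIP label 2S; C3/C4 mixture) | O=CC1C(O)c2c(OCc3ccccc3)cc(OCc3ccccc3)cc2O[C@@H]1c1cc(OCc2ccccc2)c(OCc2ccccc2)c(OCc2ccccc2)c1 | intermediate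
11 | (2R)-5,7-bis(benzyloxy)-2-[3,4,5-tris(benzyloxy)phenyl]-2H-chromene-3-carbaldehyde | O=CC1=Cc2c(OCc3ccccc3)cc(OCc3ccccc3)cc2O[C@@H]1c1cc(OCc2ccccc2)c(OCc2ccccc2)c(OCc2ccccc2)c1 | intermediate
12 | (2R)-5,7-bis(benzyloxy)-2-[3,4,5-tris(benzyloxy)phenyl]-2H-chromene-3-carboxylic acid | OC(=O)C1=Cc2c(OCc3ccccc3)cc(OCc3ccccc3)cc2O[C@@H]1c1cc(OCc2ccccc2)c(OCc2ccccc2)c(OCc2ccccc2)c1 | intermediate
13 | (2R)-5,7-bis(benzyloxy)-2-[3,4,5-tris(benzyloxy)phenyl]-2H-chromene-3-carbonyl azide | [N-]=[N+]=NC(=O)C1=Cc2c(OCc3ccccc3)cc(OCc3ccccc3)cc2O[C@@H]1c1cc(OCc2ccccc2)c(OCc2ccccc2)c(OCc2ccccc2)c1 | intermediate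
14 | (2R)-5,7-bis(benzyloxy)-3-isocyanato-2-[3,4,5-tris(benzyloxy)phenyl]-2H-chromene | O=C=NC1=Cc2c(OCc3ccccc3)cc(OCc3ccccc3)cc2O[C@@H]1c1cc(OCc2ccccc2)c(OCc2ccccc2)c(OCc2ccccc2)c1 | intermediate
15 | (2R)-5,7-bis(benzyloxy)-2-[3,4,5-tris(benzyloxy)phenyl]-2H-chromen-3-amine | NC1=Cc2c(OCc3ccccc3)cc(OCc3ccccc3)cc2O[C@@H]1c1cc(OCc2ccccc2)c(OCc2ccccc2)c(OCc2ccccc2)c1 | intermediate
16 | (2R)-5,7-bis(benzyloxy)-2-[3,4,5-tris(benzyloxy)phenyl]chroman-3-one | O=C1Cc2c(OCc3ccccc3)cc(OCc3ccccc3)cc2O[C@@H]1c1cc(OCc2ccccc2)c(OCc2ccccc2)c(OCc2ccccc2)c1 | intermediate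
17 | (2R,3R)-5,7-bis(benzyloxy)-2-[3,4,5-tris(benzyloxy)phenyl]chroman-3-ol (2,3-cis) | O[C@@H]1Cc2c(OCc3ccccc3)cc(OCc3ccccc3)cc2O[C@@H]1c1cc(OCc2ccccc2)c(OCc2ccccc2)c(OCc2ccccc2)c1 | intermediate
18 | methyl 4-hydroxybenzoate | COC(=O)c1ccc(O)cc1 | starting material
19 | methyl 4-(benzyloxy)benzoate | COC(=O)c1ccc(OCc2ccccc2)cc1 | intermediate
20 | 4-(benzyloxy)benzoic acid | OC(=O)c1ccc(OCc2ccccc2)cc1 | intermediate
21 | 4-(benzyloxy)benzoyl chloride | ClC(=O)c1ccc(OCc2ccccc2)cc1 | intermediate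
22 | (2R,3R)-5,7-bis(benzyloxy)-2-[3,4,5-tris(benzyloxy)phenyl]chroman-3-yl 4-(benzyloxy)benzoate | O=C(O[C@@H]1Cc2c(OCc3ccccc3)cc(OCc3ccccc3)cc2O[C@@H]1c1cc(OCc2ccccc2)c(OCc2ccccc2)c(OCc2ccccc2)c1)c1ccc(OCc2ccccc2)cc1 | intermediate
23 | epigallocatechin 3-O-(4-hydroxybenzoate), (2R,3R) | O=C(O[C@@H]1Cc2c(O)cc(O)cc2O[C@@H]1c1cc(O)c(O)c(O)c1)c1ccc(O)cc1 | target

**Totals**
Total step count: 13.
Longest linear sequence: 8 steps (3 → 4 → 5 → 6 → 7 → 8 → 12 → 13; the branch 1 → 2 → 5 … is equally long), i.e. 8/13 of the total.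

**Steps most likely to fail, with fallbacks**

Step 5. The salicylaldehyde is electron-rich, hydrogen-bonded and flanked by two ortho oxygens, so the domino reaction may be slow or give modest ee. Fallback: setting out from 4 and 8, the same oxa-Michael/aldol condensation is run without an asymmetric catalyst (K2CO3, dioxane, 90 °C, or pyrrolidine/PhCO2H) to give the racemic 5,7-bis(benzyloxy)-2-[3,4,5-tris(benzyloxy)phenyl]-2H-chromene-3-carbaldehyde F1. The enantiomers are then separated by preparative chiral SFC; the unwanted (2S)-enantiomer is re-racemised with pyrrolidine (reversible oxa-Michael) and recycled. The route is rejoined at 11.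

Step 7. The Curtius/hydrolysis sequence ends in warm aqueous acid, where the C2–H of ketone 16 (α to C=O, benzylic, α-oxy) may epimerise or the ketone may decompose. Fallback: setting out from 11, Tsuji–Wilkinson decarbonylation (RhCl(PPh3)3, toluene, reflux) gives the flav-3-ene 5,7-bis(benzyloxy)-2-[3,4,5-tris(benzyloxy)phenyl]-2H-chromene F2 (same arrangement at C2, CIP label 2S). Hydroboration–oxidation (BH3·THF, 0 °C; then NaOH/H2O2) places boron at C3 anti to the aryl group and gives the 2,3-trans alcohol (2R,3S)-5,7-bis(benzyloxy)-2-[3,4,5-tris(benzyloxy)phenyl]chroman-3-ol F3. Dess–Martin periodinane (CH2Cl2, rt, neutral) then gives the ketone, so the route is rejoined at 16.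

Step 2. Bis-benzylation of the phloroglucinol aldehyde can give mono/tri-ether mixtures and C-benzylation. Fallback: setting out from 3, exhaustive benzylation (BnBr in excess, K2CO3, DMF, 60 °C) gives 2,4,6-tris(benzyloxy)benzaldehyde F4. One ortho benzyl ether is then cleaved under chelation control by the aldehyde (MgBr2·OEt2, toluene/Et2O, reflux), and the route is rejoined at 4.

**Further compounds**
F1 | step 5 | racemic 5,7-bis(benzyloxy)-2-[3,4,5-tris(benzyloxy)phenyl]-2H-chromene-3-carbaldehyde | O=CC1=Cc2c(OCc3ccccc3)cc(OCc3ccccc3)cc2OC1c1cc(OCc2ccccc2)c(OCc2ccccc2)c(OCc2ccccc2)c1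
F2 | step 7 | (2S)-5,7-bis(benzyloxy)-2-[3,4,5-tris(benzyloxy)phenyl]-2H-chromene | C1=Cc2c(OCc3ccccc3)cc(OCc3ccccc3)cc2O[C@@H]1c1cc(OCc2ccccc2)c(OCc2ccccc2)c(OCc2ccccc2)c1
F3 | step 7 | (2R,3S)-5,7-bis(benzyloxy)-2-[3,4,5-tris(benzyloxy)phenyl]chroman-3-ol | O[C@H]1Cc2c(OCc3ccccc3)cc(OCc3ccccc3)cc2O[C@@H]1c1cc(OCc2ccccc2)c(OCc2ccccc2)c(OCc2ccccc2)c1
F4 | step 2 | 2,4,6-tris(benzyloxy)benzaldehyde | O=Cc1c(OCc2ccccc2)cc(OCc2ccccc2)cc1OCc1ccccc1
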